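If reagent holds one steady level, the bench rule says, a short-lived intermediate splits in a constant ratio (pseudo-first-order thinking), so I began by carrying the red ratio over to noon and summer. Starting material is fed into the first phase, reagent comes from the second, and I had the red run to forecast noon and summer.

| setting | red | noon | summer |
|---|---|---|---|
| starting material | 0.10 M (fed, over 3.0 d) | 0.10 M (fed, over 3.0 d) | 0.10 M (fed, over 3.0 d) |
| reagent in the second phase | 3.7 equiv | 2.50 equiv | 5.00 equiv |
| remark | run made earlier |  |  |
| time |  | 8.0 d | 8.0 d |
| volume of the second phase over the first |  | 0.25 | 0.25 |

red run (percent of the starting material charged)

| time / d | target / % | starting material / % | over-reaction product / % | over-reacted product / % |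
|---|---|---|---|---|
| 0.625 | 1.1 | 13.3 | 0.9 | 5.1 |
| 1.25 | 4.6 | 16.2 | 5.3 | 14.9 |
| 2.08 | 5.2 | 18.0 | 7.9 | 33.5 |
| 2.50 | 4.7 | 21.4 | 13.3 | 43.2 |
| 3.00 | 5.6 | 23.3 | 16.2 | 53.6 |
| 4.00 | 2.5 | 7.4 | 23.2 | 67.4 |

(each reading ± 1 percentage point)

- in the second phase: reagent in the second phase; everything else is in the first
- charges count per volume of the first phase; a concentration in a rate is the amount of a species over the volume of its own phase; every rate counts per litre of the first phase
- the earlier runs hold the two phases in the same ratio of volumes as the flask asked about
- percentages count the whole charge, also what has not yet gone in

* which of these there is most of at the end, counted by the starting material in it, noon (target / over-reaction product / over-reacted product / starting material)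
* which of these there is most of at the end, counted by the starting material in it, summer (target / over-reaction product / over-reacted product / starting material)
* how much there is at the end of the one of these that leads, in percent of the starting material charged: noon
* how much there is at the end of the one of these that leads, in percent of the starting material charged: summer

At 4.00 d the red run held 67.4% over-reacted product and 23.2% over-reaction product, so over-reacted product had a share of 74.4% of the two. Carried over, that gave noon and summer the same share. But the red ratio drifted: it was 3.31 at 3.00 d, and over the last interval it was 1.97, though a scatter of 1 percentage point leaves that rough.

I supposed that over-reacted product costs two equivalents of reagent and over-reaction product one. A finished flask at the red share then uses reagent equal to 174% of the starting material charged, which is 34.9% of the summer charge of reagent but 69.8% of the noon charge. The rule asks for one steady level of reagent, but the noon charge is 0.676 times the red charge and the summer charge 1.35 times it, so I did not carry the red ratio across these charges.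

So I carried the split per equivalent instead: the ratio of the two products divided by the equivalents of reagent left on average, at a charge of 0.10 M. The red run gave 1.00 per equivalent. Assuming complete conversion, noon keeps 1.63 equivalents on average, so its ratio is 1.63 and its share 62.0%. Summer keeps 4.13, so its ratio is 4.14 and its share 80.5%.

The forecast, noting that “the over-reacted route needs reagent and the other may not”, named over-reacted product for noon and over-reacted product for summer. Its figures were 58% and 76%, each lower than mine.

Over-reacted product led in both flasks, with 61.3% at noon and 81.3% in summer, 5.3 points above the forecast.

    starting material + reagent in the reaction phase → target (k = 0.310 L mol⁻¹ h⁻¹)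
    reagent in the reaction phase ⇌ reagent in the second phase, rate k2*([reagent in the reaction phase] - [reagent in the second phase]/K2) per volume of the first phase (partition coefficient = 1.60, kL = 0.150 h⁻¹)
    target → over-reaction product (k = 0.0600 h⁻¹)
    reagent in the reaction phase + target → over-reacted product (k = 0.920 L mol⁻¹ h⁻¹)

Noon still held 2.1% of starting material at 8.00 d. A neighbour of noon charged at 0.17 M, with the same equivalents, has each equivalent 1.70 times as concentrated. The split per equivalent, scaled by that factor, gives a ratio of 2.77 and a share of 73.5%, and that neighbour ended with 72.5% over-reacted product.

(Readings and results are simulated with made-up constants; the scatter is artificial.)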